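The earlier runs and the new flask were computed from invented constants; noise was put on by code.

- The pitfall in the ochre run, which is this very flask followed so far, was to read the curves as one pool of conformers feeding two products, although the isomer of the product already stood flat at 49.9% after 10.0 s while the target was still climbing from 27.5%.

| flask | starting material | other conformer | protic impurity | remark | time |
|---|---|---|---|---|---|
| ochre | 0.10 M | 1 equiv | 5 mM | the very flask that is asked about, followed so far |  |
| flask | 0.10 M | 1.00 equiv | 5.00 mM |  | 2.0 min |

- ochre (time / s: target / %, isomer of the product / %): 10.0: 27.5, 49.9; 12.0: 31.5, 50.3; 15.0: 33.7, 48.2; 25.0: 41.8, 48.0; 40.0: 47.2, 50.6; 60.0: 47.1, 49.5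

(standard deviation of a reading: 1 percentage point)

* ratio of target to isomer of the product at 0.080 s
* ratio of target to isomer of the product at 2.0 min

- what was read earlier has a scatter of 1 percentage point, one standard deviation

- I began with the main steps, taking each conformer to run first-order in its own concentration to its own product, starting material to target and other conformer to isomer of the product, so that in this picture equal charges gave a late ratio of one.
- Then I added the protic impurity: on the supposition that every bit of it took starting material, my estimate for this flask was a loss of 2.50% of the charge from the target side and a ratio of 0.950.
- For the rest I turned to the plateaus and kept the charge memory, the flat target over the flat isomer of the product at equal charges, 0.942 as read from the last two ochre readings; under kinetic control, I took the late ratio of a flask with the same starting material and protic impurity to be this number divided by its equivalents of other conformer.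
- I committed to that reading for the late ratio of this flask, but I gave no figure for the early ratio, since the first reading came far later than the time asked.
- The forecast gave 0.015 for the early ratio and 0.95 for the late one, and said of the early one: “This is poorly bounded”.
- This flask gave 0.120 at 0.080 s and 0.941 at 2.0 min, so the forecast's early ratio stood low by a factor of 8.00, while its late ratio lay within the margin.

    starting material + protic impurity → quenched substrate (k = 0.760 M⁻¹ s⁻¹)
    third conformer → third product (k = 0.476 s⁻¹)
    other conformer → isomer of the product (k = 0.699 s⁻¹)
    starting material → target (k = 0.0818 s⁻¹)
    other conformer ⇌ third conformer (K = 3.10, k = 0.0181 s⁻¹)
    starting material ⇌ other conformer (K = 0.223, k = 0.00542 s⁻¹)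

- Starting material went to target at 0.0818 s⁻¹, more slowly than other conformer went to isomer of the product at 0.699 s⁻¹, and at equal charges their quotient of 0.117 stands beside the early ratio of this flask. Starting material crossed to other conformer far more slowly still, at 0.00542 s⁻¹, with a net 1.38% of the charge turned over by 2.0 min.
- In the neighbour flask with 4.00 equiv of other conformer, the charge memory gives a late ratio of 0.236, and the computed result there is 0.269.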